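| flask | starting material | remark | time |
|---|---|---|---|
| eta | 3 M | the very flask that is asked about, followed so far |  |
| beta | 2 M | run made earlier |  |
| flask | 3.0 M |  | 12 min |

| run | time / min | target / % | crystals / % |
|---|---|---|---|
| eta | 0.833 | 32 | 1 |
| eta | 1.50 | 26 | 2 |
| eta | 2.50 | 22 | 0 |
| eta | 3.00 | 17 | 0 |
| eta | 4.00 | 21 | 2 |
| eta | 5.00 | 13 | 0 |
| eta | 6.00 | 12 | 0 |
| beta | 1.33 | 30 | 0 |
| beta | 2.50 | 24 | 0 |
| beta | 4.00 | 22 | 0 |
| beta | 5.00 | 19 | 2 |
| beta | 6.00 | 16 | 0 |
| beta | 8.00 | 15 | 1 |

(each reading ± 2 percentage points)

1. how much target and crystals together there is at 12 min, in percent of the starting material charged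
2. concentration of target in solution at 12 min, in percent of saturation

- target is meant together with its crystals
- solid, in amounts per volume of the solution: crystals
- the earlier runs were read with a standard deviation of 2 percentage points

By 0.833 min the eta flask already reads 32% target, so we assume that the first turning of the starting material, our limiting reagent, is over by then, and we keep the books on what was charged. Crystals get no entry, since their readings reach 2%, within the scatter of 2 points.

Target gets the one entry we can read. At 4.00 min the beta run, charged with 2 M, reads 22% and the eta flask 21%, so we pool both runs in percent: 29.3% near 1.22 min, 21.2% near 3.20 min, and 15.0% near 6.00 min. The fall slows, from 8.1 points in 1.98 min to 6.2 points in 2.80 min. We therefore let it run in proportion to the excess over a floor. That excess has a half-life of 2.62 min, and the floor, the share of the charge at which target comes to rest, reads 9.73%, with the scatter of the readings in it.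

Our books at 12 min then show 10.8% target and 89.2% in forms unread. The eta flask read 0.960 M of target at 0.833 min with its crystal reading within the scatter, so we estimate sat to lie under 33.8%, an estimate that carries the scatter of that reading.

The forecast differs, with 7.5% (5.5% to 10%) of target and crystals together, on the ground that “decay looks second order in target”, and with 14% (4% to 27%) of saturation.

The flask gives 10.9% of target and crystals together and 23.3% of saturation.

    starting material ⇌ target (K = 5.33, k = 0.0666 s⁻¹)
    starting material ⇌ isomer of the product (K = 5.56, k = 0.0366 s⁻¹)
    starting material ⇌ third isomer (K = 42.0, k = 0.0531 s⁻¹)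
    crystals ⇌ target, rate k4*(cs4 - [target]) while solid is left; crystals form when [target] > cs4 (solubility = 1.40 M, k = 0.0734 s⁻¹)

At 12.0 min the unread entry holds third isomer at 75.2% of the charge. The answer stands 1.2 points over our floor. Floor and half-life, reckoned from 3.20 min for the same flask read at 5.0 min, give 16.9%, and that flask holds 15.7%.

The numbers in the tables are simulated for substances that don't exist; the scatter is artificial.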